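No constants are given for the proposed steps, so I read two times off the earlier runs instead.

all flasks: L 0.50 mM

| flask | E | Z | temperature | remark | time |
|---|---|---|---|---|---|
| teal | 0.26 mM | 0.50 mM | 5 °C | run made earlier |  |
| red | 0.39 mM | 0.50 mM | 35 °C | run made earlier |  |
| grey | 0.525 mM | 0.25 mM | 5 °C | run made earlier |  |
| gamma | 0.525 mM | 0.500 mM | 60 °C |  | 2.5 min |
| beta | 0.525 mM | 0.500 mM | 35 °C |  | 2.5 min |
| alpha | 0.525 mM | 0.500 mM | 10 °C |  | 2.5 min |

| run | time / min | D / % | J / % |
|---|---|---|---|
| teal | 4.00 | 21 | 0 |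
| teal | 6.00 | 21 | 4 |
| teal | 10.0 | 30 | 8 |
| teal | 15.0 | 27 | 11 |
| teal | 30.0 | 24 | 23 |
| teal | 50.0 | 21 | 32 |
| red | 0.667 | 16 | 1 |
| red | 2.50 | 16 | 16 |
| red | 3.00 | 14 | 19 |
| red | 5.00 | 7 | 28 |
| red | 8.00 | 7 | 30 |
| red | 10.0 | 2 | 37 |
| grey | 10.0 | 12 | 4 |
| grey | 20.0 | 9 | 5 |
| grey | 30.0 | 6 | 9 |
| grey | 40.0 | 7 | 14 |
| grey | 50.0 | 6 | 15 |

(each reading ± 2 percentage points)

- the earlier runs were read with a standard deviation of 2 percentage points
- steps that have been proposed: L <-> Q; L + Z -> D; Z + E -> X; D + X -> J

1. the flask that comes out highest in amount of D, in percent of the L charged, or "all alike" when all lie within 1.5 percentage points (gamma / beta / alpha / all alike)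
2. D at the end, in percent of the L charged, gamma
3. D at the end, in percent of the L charged, beta
4. D at the end, in percent of the L charged, alpha

The concentration that sets the order of D's loss is X: J forms by D + X, so at a given X the loss of D is pseudo-first-order. In red, at 35 °C, I get

τD = 1.96 min

This τD is the life of D, the D present divided by the rate at which J grows. Against it stands τM, the D + J finally read in red divided by their early rate of forming:

τM = 1.53 min

D rises over τM and falls over τD, and in these red readings τD is longer than τM by a factor of 1.28. Treated as a first-order chain, this gives at 2.5 min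

D ≈ 14.9%

That is my estimate for red at that time, where the reading is 16%; beta has more E than red, so I expect beta to lie somewhat lower. Teal, at 5 °C, reads τD = 42.5 min, far longer than the 2.5 min asked. Alpha is warmer than teal and has more E, so that reading carries over roughly, but I expect alpha to keep what it makes and put it first.

The forecast says alpha, with 14%, 10% and 0.5% for alpha, beta and gamma, and for gamma that “D is eaten by excess X”; its beta lies below my estimate for red.

The flask gives alpha highest, with 15.5%, 11.2% and 0.621% for alpha, beta and gamma.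

    L ⇌ Q (K = 2.10, k = 0.160 s⁻¹, Ea = 96.0 kJ mol⁻¹, ΔH = 25.0 kJ mol⁻¹)
    L + Z → D (k = 42.0 L mol⁻¹ s⁻¹, Ea = 39.0 kJ mol⁻¹)
    Z + E → X (k = 70.0 L mol⁻¹ s⁻¹, Ea = 37.0 kJ mol⁻¹)
    D + X → J (k = 200 L mol⁻¹ s⁻¹, Ea = 50.0 kJ mol⁻¹)
    (constants at 60 °C)

Beta ends with 18.0% of its Z left. Over beta's second half, τD as read in red turns beta's mean D into a J gain of 8.4 percentage points, and beta shows 9.2 points. The same quotient in gamma, over its second half, gives 0.426 min, shorter than τD from red.

(The runs stem from a simulated flask with constants of no real substance; the scatter is artificial.)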